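**Retrosynthetic overview**

1. Late stage: the two formyl groups, the free phenols, the C1' isobutyl group (o-quinone methide alkylation) and the C10 methyl carbinol are added to the trans-hydroazulene diketone 16, which already carries the arene as an aryl ketone at C1' (guaiane numbering).
2. Key disconnection: bonds C1–C2 and C3–C4 of the cyclopentane. C1 is the α-carbon of the C10 ketone in the seven-membered ring, C4 is the α-carbon of the C1' aryl ketone, and both are bonded to ring-fusion carbon C5, so a regiodefined 1,3-bis-enolate can be stapled with a two-carbon bis-electrophile (ethylene sulfate).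
3. The bis-enolate comes from silyl enol ether 12, the Mukaiyama–Michael adduct of enol ether 11 and (R)-5-isopropenylcycloheptenone 8; the silyl group stores the C1 regiochemistry and is lost in the key step.
4. Enone 8 comes from (R)-limonene by cleavage of the ring alkene (C7 stereocentre kept), two methylenations and ring-closing metathesis.
5. Ring order: seven-membered ring (step 4), then five-membered ring (step 8); stereochemical relay C7 → C5 → C1 and C4 → C10 and C1'.

Key step: step 8

Remark on numbering: guaiane numbering is used for the core (C1 and C5 ring-fusion carbons, C2 and C3 the CH2 groups of the five-membered ring, C4 the quaternary carbon, C7 the isopropenyl-bearing carbon, C10 the carbinol carbon, C1' the benzylic carbon). With the 7-isopropenyl group drawn β, the target has H1 α, H5 β, 4-CH3 α, 4-C1' β, 10-OH α, 10-CH3 β, i.e. (1R,4S,5S,7R,10R,1'R).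

Remark on the chemistry: the facial selectivities claimed in steps 7, 9 and 13 are predictions from conformational models, not established results.

**Route**

Step 1
Reactants: 1 (R)-(+)-limonene
Product: 3 (3R)-6-oxo-3-(prop-1-en-2-yl)heptanal, via ozonide 2 (not isolated)
Conditions: O3 (1.0 equiv, Sudan red end point), CH2Cl2, −78 °C; PPh3, −78 °C → rt
Reagents that add atoms: ozone, [O-][O+]=O
Why: Chemoselective ozonolysis; the trisubstituted ring alkene is more electron-rich than the isopropenyl group and should be cleaved first, leaving the stereocentre untouched.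

Step 2
Reactants: 3 (3R)-6-oxo-3-(prop-1-en-2-yl)heptanal
Product: 4 (5R)-5-(prop-1-en-2-yl)oct-7-en-2-one
Conditions: Ph3PCH3Br (1.05 equiv), KOt-Bu (1.0 equiv), THF, −78 → 0 °C
Reagents that add atoms: methyltriphenylphosphonium bromide, C[P+](c1ccccc1)(c1ccccc1)c1ccccc1.[Br-]
Why: Wittig methylenation; with one equivalent of ylide the aldehyde should react much faster than the methyl ketone.

Step 3
Reactants: 4 (5R)-5-(prop-1-en-2-yl)oct-7-en-2-one
Product: 7 (6R)-6-(prop-1-en-2-yl)nona-1,8-dien-3-one, via Mannich base 5 (not isolated), via methiodide 6 (not isolated)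
Conditions: LiN(i-Pr)2, THF, −78 °C; CH2=NMe2 I, −78 °C → rt; MeI, rt; NaHCO3 (aq), CH2Cl2
Reagents that add atoms: dimethyl(methylene)ammonium iodide, C=[N+](C)C.[I-]
Why: Kinetic enolization at the methyl group, Mannich reaction, N-quaternization and E1cB elimination, the standard Mannich-base route to a vinyl ketone.

Step 4
Reactants: 7 (6R)-6-(prop-1-en-2-yl)nona-1,8-dien-3-one
Product: 8 (5R)-5-(prop-1-en-2-yl)cyclohept-2-en-1-one
Conditions: second-generation Grubbs catalyst (3 mol %), CH2Cl2 (0.01 M), 40 °C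
Reagents that add atoms: none
Why: Ring-closing metathesis; the catalyst should load on the monosubstituted alkene and close onto the vinyl ketone to the seven-membered enone, the 1,1-disubstituted isopropenyl group being a poor metathesis partner.

Step 5
Reactants: 9 1,3,5-trimethoxybenzene
Product: 10 1-(2,4,6-trimethoxyphenyl)propan-1-one
Conditions: (EtCO)2O (1.2 equiv), Bi(OTf)3 (5 mol %), MeNO2, 50 °C
Reagents that add atoms: propanoic anhydride, CCC(=O)OC(=O)CC
Why: Friedel–Crafts acylation of a very electron-rich arene; the ketone product is deactivated, so monoacylation is expected.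

Step 6
Reactants: 10 1-(2,4,6-trimethoxyphenyl)propan-1-one
Product: 11 (Z)-trimethyl{[1-(2,4,6-trimethoxyphenyl)prop-1-en-1-yl]oxy}silane
Conditions: TMSOTf (1.2 equiv), Et3N (1.5 equiv), CH2Cl2, 0 °C
Reagents that add atoms: trimethylsilyl trifluoromethanesulfonate, C[Si](C)(C)OS(=O)(=O)C(F)(F)F
Why: Soft enolization with O-silylation gives the silyl enol ether (Z expected; the geometry is not carried into the product).

Step 7
Reactants: 8 (5R)-5-(prop-1-en-2-yl)cyclohept-2-en-1-one; 11 (Z)-trimethyl{[1-(2,4,6-trimethoxyphenyl)prop-1-en-1-yl]oxy}silane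
Product: 12 2-[(1S,6R)-6-(prop-1-en-2-yl)-3-(trimethylsilyloxy)cyclohept-2-en-1-yl]-1-(2,4,6-trimethoxyphenyl)propan-1-one (both epimers at C4)
Conditions: Tf2NH (2 mol %), CH2Cl2, −78 °C; Et3N quench, concentrate, use crude
Reagents that add atoms: none
Why: Mukaiyama–Michael addition with silyl transfer (TMSNTf2 formed in situ) should deliver the adduct as its C10 silyl enol ether, which fixes the later enolate at C1; C5 is expected trans to the isopropenyl group two carbons away by addition to the enone face opposite this pseudo-equatorial substituent, as for 5-substituted cycloalkenones, and the C4 configuration is irrelevant because C4 is re-enolized in step 8.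

Step 8
Reactants: 12 2-[(1S,6R)-6-(prop-1-en-2-yl)-3-(trimethylsilyloxy)cyclohept-2-en-1-yl]-1-(2,4,6-trimethoxyphenyl)propan-1-one
Product: 16 (1S,3aR,7R,8aS)-1-methyl-7-(prop-1-en-2-yl)-1-(2,4,6-trimethoxybenzoyl)octahydroazulen-4(1H)-one, via lithium enolate 13 (not isolated), via dilithium bis-enolate 14 (not isolated), via lithium alkyl sulfate 15 (not isolated)
Conditions: LiN(i-Pr)2 (1.05 equiv), THF, −78 °C; MeLi (1.05 equiv), −78 → −20 °C; DMPU, 1,3,2-dioxathiolane 2,2-dioxide (1.05 equiv), −78 → 40 °C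
Reagents that add atoms: 1,3,2-dioxathiolane 2,2-dioxide (ethylene sulfate), O=S1(=O)OCCO1
Why: Deprotonation of the only acidic C–H (C4–H, α to the aryl ketone) and Si–O cleavage of the enol ether by MeLi give the regiodefined dilithium 1,3-bis-enolate 14, whose two nucleophilic carbons C1 and C4 are both bonded to C5. The less hindered cycloheptanone enolate carbon C1 should open the cyclic sulfate by SN2 (bond C1–C2), and the remaining tetrasubstituted aryl ketone enolate then displaces the alkyl sulfate intramolecularly (bond C3–C4), a 5-(enolexo)-exo-tet closure of the cyclopentane that is trans-fused to the seven-membered ring. The closest known reaction types are regiospecific lithium enolate generation from a silyl enol ether followed by alkylation, and the double C-alkylation of enolates by 1,2-cyclic sulfates used to make cyclopropanes from malonates. C1 is set by alkylation trans to the C5 side chain (the usual 2,3-trans outcome for β-substituted cycloalkanone enolates); C4 is set in the ring closure by allylic 1,3-strain, H5 eclipsing the enolate C=C so that the electrophile tethered to C1 adds to the face that leaves the aroyl group cis to H5 and the methyl group cis to C6. The step needs C1-before-C4 alkylation and C- over O-alkylation: the shielding of the C4 enolate by the 2,6-dimethoxyaryl group and the seven-membered ring that O-closure would require should secure both. Because both carbonyls are enolates until the first bond is formed, no ketone with acidic hydrogens is present at the start.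

Step 9
Reactants: 16 (1S,3aR,7R,8aS)-1-methyl-7-(prop-1-en-2-yl)-1-(2,4,6-trimethoxybenzoyl)octahydroazulen-4(1H)-one
Product: 17 [(1S,3aR,4R,7R,8aS)-4-hydroxy-1,4-dimethyl-7-(prop-1-en-2-yl)decahydroazulen-1-yl](2,4,6-trimethoxyphenyl)methanone
Conditions: MeAl(OAr)2 (Ar = 2,6-t-Bu2-4-MeC6H2; 3 equiv, from AlMe3 and ArOH), toluene, −78 °C; MeLi (3 equiv), −78 °C
Reagents that add atoms: methyllithium, [Li]C
Why: Amphiphilic carbonyl alkylation; the bulky aluminium Lewis acid should bind the unhindered C10 ketone on its equatorial side so that MeLi enters axially, anti to the axial H1, giving the 10β-methyl 10α-ol, while the neopentyl 2,6-dimethoxyaryl ketone is too hindered to react.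

Step 10
Reactants: 17 [(1S,3aR,4R,7R,8aS)-4-hydroxy-1,4-dimethyl-7-(prop-1-en-2-yl)decahydroazulen-1-yl](2,4,6-trimethoxyphenyl)methanone
Product: 18 (2-hydroxy-4,6-dimethoxyphenyl)[(1S,3aR,4R,7R,8aS)-4-hydroxy-1,4-dimethyl-7-(prop-1-en-2-yl)decahydroazulen-1-yl]methanone
Conditions: MgI2·OEt2 (2 equiv), THF–toluene, 60 °C; NH4Cl (aq)
Reagents that add atoms: none
Why: Chelation-assisted ortho-demethylation; magnesium bridges the ketone oxygen and an ortho methoxy group and iodide removes that methyl by SN2, the reaction stopping at the chelated phenoxide (the two ortho groups are equivalent).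

Step 11
Reactants: 18 (2-hydroxy-4,6-dimethoxyphenyl)[(1S,3aR,4R,7R,8aS)-4-hydroxy-1,4-dimethyl-7-(prop-1-en-2-yl)decahydroazulen-1-yl]methanone
Product: 19 2-{hydroxy[(1S,3aR,4R,7R,8aS)-4-hydroxy-1,4-dimethyl-7-(prop-1-en-2-yl)decahydroazulen-1-yl]methyl}-3,5-dimethoxyphenol (both carbinol epimers)
Conditions: LiAlH4 (3 equiv), THF, 0 °C → rt; sodium potassium tartrate (aq)
Reagents that add atoms: none
Why: Hydride reduction of the aryl ketone to the o-hydroxybenzylic alcohol; both epimers are used because this carbon becomes trigonal in step 13.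

Step 12
Reactants: 19 2-{hydroxy[(1S,3aR,4R,7R,8aS)-4-hydroxy-1,4-dimethyl-7-(prop-1-en-2-yl)decahydroazulen-1-yl]methyl}-3,5-dimethoxyphenol
Product: 20 tert-butyl 2-{hydroxy[(1S,3aR,4R,7R,8aS)-4-hydroxy-1,4-dimethyl-7-(prop-1-en-2-yl)decahydroazulen-1-yl]methyl}-3,5-dimethoxyphenyl carbonate
Conditions: Boc2O (1.05 equiv), i-Pr2NEt, DMAP (5 mol %), CH2Cl2, 0 °C
Reagents that add atoms: di-tert-butyl dicarbonate, CC(C)(C)OC(=O)OC(=O)OC(C)(C)C
Why: Chemoselective O-acylation of the phenol (the hindered secondary and tertiary alcohols should not react) installs the group that permits o-quinone methide formation at low temperature.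

Step 13
Reactants: 20 tert-butyl 2-{hydroxy[(1S,3aR,4R,7R,8aS)-4-hydroxy-1,4-dimethyl-7-(prop-1-en-2-yl)decahydroazulen-1-yl]methyl}-3,5-dimethoxyphenyl carbonate
Product: 22 2-{(1R)-1-[(1S,3aR,4R,7R,8aS)-4-hydroxy-1,4-dimethyl-7-(prop-1-en-2-yl)decahydroazulen-1-yl]-3-methylbutyl}-3,5-dimethoxyphenol, via quinone methide 21 (not isolated)
Conditions: i-BuMgBr (4 equiv), THF, −78 → 0 °C; NH4Cl (aq)
Reagents that add atoms: isobutylmagnesium bromide, CC(C)C[Mg]Br
Why: o-Quinone methide alkylation; the benzylic magnesium alkoxide takes over the carbonate, the phenoxide expels tert-butyl carbonate, and a further equivalent of Grignard reagent adds 1,4 with rearomatization. The (R) configuration at C1' is expected from addition to the methide face anti to the C5 branch of the neighbouring quaternary carbon, in the conformer that keeps the small 4-methyl group in the methide plane (allylic 1,3-strain).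

Step 14
Reactants: 22 2-{(1R)-1-[(1S,3aR,4R,7R,8aS)-4-hydroxy-1,4-dimethyl-7-(prop-1-en-2-yl)decahydroazulen-1-yl]-3-methylbutyl}-3,5-dimethoxyphenol
Product: 23 2,4-dibromo-6-{(1R)-1-[(1S,3aR,4R,7R,8aS)-4-hydroxy-1,4-dimethyl-7-(prop-1-en-2-yl)decahydroazulen-1-yl]-3-methylbutyl}-3,5-dimethoxyphenol
Conditions: NBS (2.05 equiv), CH2Cl2, −40 → 0 °C, dark
Reagents that add atoms: N-bromosuccinimide, O=C1CCC(=O)N1Br
Why: Electrophilic aromatic bromination at the only two free positions of the phloroglucinol-type ring, which should be much faster than any reaction of NBS with the isopropenyl group.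

Step 15
Reactants: 23 2,4-dibromo-6-{(1R)-1-[(1S,3aR,4R,7R,8aS)-4-hydroxy-1,4-dimethyl-7-(prop-1-en-2-yl)decahydroazulen-1-yl]-3-methylbutyl}-3,5-dimethoxyphenol
Product: 25 4-hydroxy-5-{(1R)-1-[(1S,3aR,4R,7R,8aS)-4-hydroxy-1,4-dimethyl-7-(prop-1-en-2-yl)decahydroazulen-1-yl]-3-methylbutyl}-2,6-dimethoxybenzene-1,3-dicarbaldehyde, via aryldilithium 24 (not isolated)
Conditions: MeLi (2.1 equiv), THF, −78 °C; t-BuLi (4.4 equiv), −78 °C; DMF (10 equiv), −78 → 0 °C; NH4Cl (aq)
Reagents that add atoms: N,N-dimethylformamide, CN(C)C=O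
Why: Deprotonation of the two hydroxyls, double bromine–lithium exchange (each aryllithium is flanked by two oxygen donors) and formylation with DMF.

Step 16
Reactants: 25 4-hydroxy-5-{(1R)-1-[(1S,3aR,4R,7R,8aS)-4-hydroxy-1,4-dimethyl-7-(prop-1-en-2-yl)decahydroazulen-1-yl]-3-methylbutyl}-2,6-dimethoxybenzene-1,3-dicarbaldehyde
Product: 26 5-{(1R)-1-[(1S,3aR,4R,7R,8aS)-4-hydroxy-1,4-dimethyl-7-(prop-1-en-2-yl)decahydroazulen-1-yl]-3-methylbutyl}-2,4,6-trihydroxybenzene-1,3-dicarbaldehyde (CNP0594576.1)
Conditions: 4-MeC6H4SLi (8 equiv), HMPA–toluene, 110 °C; 1 M HCl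
Reagents that add atoms: none
Why: Thiolate SN2 O-demethylation of the two methoxy groups, both activated by ortho or para formyl groups; the basic conditions should spare the tertiary alcohol and the isopropenyl group.

**Compound list**

1 | (R)-(+)-limonene | C=C(C)[C@@H]1CCC(C)=CC1 | starting material
2 | limonene 1,2-ozonide (1,2,4-trioxolane across the former ring alkene) | CC12CC[C@@H](C(C)=C)CC(OO1)O2 | intermediate
3 | (3R)-6-oxo-3-(prop-1-en-2-yl)heptanal | C=C(C)[C@H](CCC(C)=O)CC=O | intermediate
4 | (5R)-5-(prop-1-en-2-yl)oct-7-en-2-one | C=C(C)[C@H](CCC(C)=O)CC=C | intermediate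
5 | (6R)-1-(dimethylamino)-6-(prop-1-en-2-yl)non-8-en-3-one (Mannich base) | C=C(C)[C@H](CCC(=O)CCN(C)C)CC=C | intermediate
6 | (6R)-N,N,N-trimethyl-3-oxo-6-(prop-1-en-2-yl)non-8-en-1-aminium iodide | C=C(C)[C@H](CCC(=O)CC[N+](C)(C)C)CC=C.[I-] | intermediate
7 | (6R)-6-(prop-1-en-2-yl)nona-1,8-dien-3-one | C=C(C)[C@H](CCC(=O)C=C)CC=C | intermediate
8 | (5R)-5-(prop-1-en-2-yl)cyclohept-2-en-1-one | C=C(C)[C@@H]1CCC(=O)C=CC1 | intermediate
9 | 1,3,5-trimethoxybenzene | COc1cc(OC)cc(OC)c1 | starting material
10 | 1-(2,4,6-trimethoxyphenyl)propan-1-one | CCC(=O)c1c(OC)cc(OC)cc1OC | intermediate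
11 | (Z)-trimethyl{[1-(2,4,6-trimethoxyphenyl)prop-1-en-1-yl]oxy}silane | C/C=C(\O[Si](C)(C)C)c1c(OC)cc(OC)cc1OC | intermediate
12 | 2-[(1S,6R)-6-(prop-1-en-2-yl)-3-(trimethylsilyloxy)cyclohept-2-en-1-yl]-1-(2,4,6-trimethoxyphenyl)propan-1-one (C5 side chain trans to isopropenyl; both C4 epimers) | C=C(C)[C@@H]1CCC(O[Si](C)(C)C)=C[C@@H](C(C)C(=O)c2c(OC)cc(OC)cc2OC)C1 | intermediate
13 | lithium enolate of 12 at the aryl ketone | C=C(C)[C@@H]1CCC(O[Si](C)(C)C)=C[C@@H](C(C)=C([O-])c2c(OC)cc(OC)cc2OC)C1.[Li+] | intermediate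
14 | dilithium 1,3-bis-enolate (cycloheptanone enolate at C1 and aryl ketone enolate at C4) | C=C(C)[C@@H]1CCC([O-])=C[C@@H](C(C)=C([O-])c2c(OC)cc(OC)cc2OC)C1.[Li+].[Li+] | intermediate
15 | dilithium salt of the C1-(2-sulfatoethyl) cycloheptanone bearing the aryl ketone enolate (C1 and C5 side chains trans) | C=C(C)[C@@H]1CCC(=O)[C@H](CCOS(=O)(=O)[O-])[C@@H](C(C)=C([O-])c2c(OC)cc(OC)cc2OC)C1.[Li+].[Li+] | intermediate
16 | (1S,3aR,7R,8aS)-1-methyl-7-(prop-1-en-2-yl)-1-(2,4,6-trimethoxybenzoyl)octahydroazulen-4(1H)-one (trans-fused; H1 α, H5 β, 4-CH3 α, aroyl β) | C=C(C)[C@@H]1CCC(=O)[C@@H]2CC[C@](C)(C(=O)c3c(OC)cc(OC)cc3OC)[C@H]2C1 | intermediate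
17 | [(1S,3aR,4R,7R,8aS)-4-hydroxy-1,4-dimethyl-7-(prop-1-en-2-yl)decahydroazulen-1-yl](2,4,6-trimethoxyphenyl)methanone | C=C(C)[C@@H]1CC[C@@](C)(O)[C@@H]2CC[C@](C)(C(=O)c3c(OC)cc(OC)cc3OC)[C@H]2C1 | intermediate
18 | (2-hydroxy-4,6-dimethoxyphenyl)[(1S,3aR,4R,7R,8aS)-4-hydroxy-1,4-dimethyl-7-(prop-1-en-2-yl)decahydroazulen-1-yl]methanone | C=C(C)[C@@H]1CC[C@@](C)(O)[C@@H]2CC[C@](C)(C(=O)c3c(O)cc(OC)cc3OC)[C@H]2C1 | intermediate
19 | 2-{hydroxy[(1S,3aR,4R,7R,8aS)-4-hydroxy-1,4-dimethyl-7-(prop-1-en-2-yl)decahydroazulen-1-yl]methyl}-3,5-dimethoxyphenol (both carbinol epimers) | C=C(C)[C@@H]1CC[C@@](C)(O)[C@@H]2CC[C@](C)(C(O)c3c(O)cc(OC)cc3OC)[C@H]2C1 | intermediate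
20 | tert-butyl 2-{hydroxy[(1S,3aR,4R,7R,8aS)-4-hydroxy-1,4-dimethyl-7-(prop-1-en-2-yl)decahydroazulen-1-yl]methyl}-3,5-dimethoxyphenyl carbonate | C=C(C)[C@@H]1CC[C@@](C)(O)[C@@H]2CC[C@](C)(C(O)c3c(OC(=O)OC(C)(C)C)cc(OC)cc3OC)[C@H]2C1 | intermediate
21 | o-quinone methide (3,5-dimethoxy-6-alkylidenecyclohexa-2,4-dienone; C10 bromomagnesium alkoxide) | C=C(C)[C@@H]1CC[C@@](C)(O[Mg]Br)[C@@H]2CC[C@](C)(C=C3C(=O)C=C(OC)C=C3OC)[C@H]2C1 | intermediate
22 | 2-{(1R)-1-[(1S,3aR,4R,7R,8aS)-4-hydroxy-1,4-dimethyl-7-(prop-1-en-2-yl)decahydroazulen-1-yl]-3-methylbutyl}-3,5-dimethoxyphenol | C=C(C)[C@@H]1CC[C@@](C)(O)[C@@H]2CC[C@](C)([C@@H](CC(C)C)c3c(O)cc(OC)cc3OC)[C@H]2C1 | intermediate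
23 | 2,4-dibromo-6-{(1R)-1-[(1S,3aR,4R,7R,8aS)-4-hydroxy-1,4-dimethyl-7-(prop-1-en-2-yl)decahydroazulen-1-yl]-3-methylbutyl}-3,5-dimethoxyphenol | C=C(C)[C@@H]1CC[C@@](C)(O)[C@@H]2CC[C@](C)([C@@H](CC(C)C)c3c(O)c(Br)c(OC)c(Br)c3OC)[C@H]2C1 | intermediate
24 | aryldilithium from 23 (dilithium alkoxide and phenoxide) | C=C(C)[C@@H]1CC[C@@](C)(O[Li])[C@@H]2CC[C@](C)([C@@H](CC(C)C)c3c(O[Li])c([Li])c(OC)c([Li])c3OC)[C@H]2C1 | intermediate
25 | 4-hydroxy-5-{(1R)-1-[(1S,3aR,4R,7R,8aS)-4-hydroxy-1,4-dimethyl-7-(prop-1-en-2-yl)decahydroazulen-1-yl]-3-methylbutyl}-2,6-dimethoxybenzene-1,3-dicarbaldehyde | C=C(C)[C@@H]1CC[C@@](C)(O)[C@@H]2CC[C@](C)([C@@H](CC(C)C)c3c(O)c(C=O)c(OC)c(C=O)c3OC)[C@H]2C1 | intermediate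
26 | 5-{(1R)-1-[(1S,3aR,4R,7R,8aS)-4-hydroxy-1,4-dimethyl-7-(prop-1-en-2-yl)decahydroazulen-1-yl]-3-methylbutyl}-2,4,6-trihydroxybenzene-1,3-dicarbaldehyde (CNP0594576.1) | C=C(C)[C@@H]1CC[C@@](C)(O)[C@@H]2CC[C@](C)([C@@H](CC(C)C)c3c(O)c(C=O)c(O)c(C=O)c3O)[C@H]2C1 | target

**Step count and risks**

Total step count: 16. Longest linear sequence: 14 steps (steps 1–4 and 7–16); steps 5 and 6 form the short convergent branch.

The three steps most likely to fail:

Step 8. After the first C–C bond is formed, the C10 ketone is free again next to a basic enolate and a leaving group. Proton transfer between them (enolate scrambling) could then lead to O-alkylation or to three-membered ring closure. First alkylation at the C4 enolate instead of C1 would erode the control of the quaternary centre.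

Step 13. The 1,4-addition to the quinone methide could proceed with poor or reversed facial selectivity, or the Grignard reagent could transfer hydride instead of the isobutyl group. The fallback reverses the order in which the two substituents are delivered to C1'. It sets out from 18: acylation of the phenol (Boc2O, DMAP) would give the aryl carbonate ketone F1. Addition of i-BuLi with CeCl3 to the ketone, carbonate transfer and elimination would give the isobutyl-substituted o-quinone methide F2, which would be reduced in the same flask by 1,4-addition of hydride (LiBH4). The fallback comes back at 22. Because hydride now enters from the face that the isobutyl group took before, the same facial bias gives the opposite configuration at C1', so this sequence is the remedy if the main step gives the epimer.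

Step 9. MeLi could attack the wrong face of the C10 carbonyl, or the ketone could enolize toward C1. The fallback replaces C-nucleophile addition by methylene transfer and hydride opening. It sets out from 16: Me2S=CH2 (from Me3SI and KN(SiMe3)2), a small nucleophile with an intrinsic preference for axial attack and no need for Lewis acid complexation, would give the spiro-epoxide F3. LiBHEt3 would open it at the CH2 terminus, and the fallback comes back at 17. Should the ring conformation invert the facial sense, Me2S(O)=CH2, which delivers the methylene group equatorially, is the complementary reagent.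

**Further compounds**

F1 | step 13 | tert-butyl 2-{[(1S,3aR,4R,7R,8aS)-4-hydroxy-1,4-dimethyl-7-(prop-1-en-2-yl)decahydroazulen-1-yl]carbonyl}-3,5-dimethoxyphenyl carbonate | C=C(C)[C@@H]1CC[C@@](C)(O)[C@@H]2CC[C@](C)(C(=O)c3c(OC(=O)OC(C)(C)C)cc(OC)cc3OC)[C@H]2C1
F2 | step 13 | isobutyl-substituted o-quinone methide (6-[1-(hydroazulenyl)-3-methylbutylidene]-3,5-dimethoxycyclohexa-2,4-dienone) | C=C(C)[C@@H]1CC[C@@](C)(O)[C@@H]2CC[C@](C)(C(CC(C)C)=C3C(=O)C=C(OC)C=C3OC)[C@H]2C1
F3 | step 9 | spiro-epoxide of 16 at C10 (CH2 β, O α): [(1'S,3a'R,7'R,8a'S)-1'-methyl-7'-(prop-1-en-2-yl)octahydro-1'H-spiro[oxirane-2,4'-azulen]-1'-yl](2,4,6-trimethoxyphenyl)methanone | C=C(C)[C@@H]1CC[C@]3(CO3)[C@@H]2CC[C@](C)(C(=O)c4c(OC)cc(OC)cc4OC)[C@H]2C1
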